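## Retrosynthetic overview

1. The target aldehyde comes from its diethyl acetal; the heptyl tether is cut between its second and third carbon from the stereocentre (sp3–sp3 Suzuki–Miyaura coupling), giving a chiral vinyl acetal and a 5-(5-bromopentyl)furan-2-ylacetate.
2. The vinyl acetal comes from an enantioselective copper-catalysed SN2′ coupling of a propanal homoenolate equivalent (the β-boryl acetal from acrolein diethyl acetal and 9-BBN) with (Z)-1-chlorohept-2-ene. This C–C bond sets the only stereocentre.
3. The (Z)-allyl chloride comes from hept-2-yn-1-ol by semi-hydrogenation and chlorination.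
4. The bromopentylfuran ester comes from furan by lithiation/alkylation with 1,5-dibromopentane, then radical C–H alkylation at C5 with methyl bromoacetate.
5. No ring is formed in the route; the furan ring is bought as furan.

In the key step whichever bisphosphine enantiomer delivers the (S)-vinyl acetal is used; the first run shows the sense of induction.

## Route

Step 1
Reactants: 1 hept-2-yn-1-ol
Product: 2 (Z)-hept-2-en-1-ol
Conditions: H2 (1 atm), 5% Pd/CaCO3 poisoned with Pb(OAc)2 (Lindlar catalyst), quinoline, EtOAc, rt
Reagents that add atoms: none
Why: Lindlar semi-hydrogenation adds hydrogen syn to the alkyne on the poisoned palladium surface, giving the Z-alkene, and quinoline suppresses over-reduction.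

Step 2
Reactants: 2 (Z)-hept-2-en-1-ol
Product: 3 (Z)-1-chlorohept-2-ene
Conditions: NCS (1.2 equiv), Me2S (1.3 equiv), CH2Cl2, −20 → 0 °C
Reagents that add atoms: N-chlorosuccinimide, ClN1C(=O)CCC1=O
Why: Corey–Kim chlorination, in which chloride displaces the alkoxysulfonium group by SN2 at the primary allylic carbon, so the Z geometry and the position of the double bond are kept.

Step 3
Reactants: 4 acrolein diethyl acetal; 3 (Z)-1-chlorohept-2-ene
Product: 6 (4S)-4-ethenyl-1,1-diethoxyoctane, via alkylborane 5 (not isolated)
Conditions: 4 (1.6 equiv), 9-BBN dimer (0.75 equiv), THF, 60 °C, 1 h; then 3 (1.0 equiv), (CuOTf)2·toluene (5 mol%), DTBM-SEGPHOS (10 mol%, the enantiomer that gives (S)-6), EtOK (1.5 equiv), 1,4-dioxane, 15 °C, 24 h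
Reagents that add atoms: none
Why: Hydroboration puts boron on the terminal carbon of the acetal to give a propanal homoenolate equivalent, and in the copper-catalysed enantioselective γ-selective allylic substitution with alkyl-9-BBN reagents (SN2′ allyl–alkyl coupling) the ethoxide-activated borate hands this alkyl group to monovalent copper, whose chiral bisphosphine complex adds to one face of the Z-alkene at the butyl-bearing γ-carbon and expels chloride, creating the (S)-stereocentre and the terminal vinyl group.

Step 4
Reactants: 7 furan; 8 1,5-dibromopentane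
Product: 10 2-(5-bromopentyl)furan, via 2-furyllithium 9 (not isolated)
Conditions: n-BuLi (1.0 equiv), THF, −78 → 0 °C; then 8 (3 equiv), −78 °C → rt; excess 8 removed by distillation
Reagents that add atoms: none
Why: α-Lithiation of furan at its most acidic C–H followed by SN2 alkylation, with excess dibromide to suppress double substitution.

Step 5
Reactants: 10 2-(5-bromopentyl)furan; 11 methyl bromoacetate
Product: 12 methyl 2-[5-(5-bromopentyl)furan-2-yl]acetate
Conditions: 11 (2 equiv), fac-Ir(ppy)3 (1 mol%), K2HPO4 (2 equiv), MeCN, blue LEDs, rt
Reagents that add atoms: none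
Why: Photoredox homolytic aromatic substitution, in which the excited iridium complex reduces the bromoacetate to the electrophilic radical •CH2CO2Me that adds to the free α-position (C5) of the electron-rich furan, and oxidation by tetravalent iridium plus loss of a proton restores the ring while the unactivated primary C–Br bond is left alone.

Step 6
Reactants: 6 (4S)-4-ethenyl-1,1-diethoxyoctane; 12 methyl 2-[5-(5-bromopentyl)furan-2-yl]acetate
Product: 15 methyl 2-{5-[(8R)-8-butyl-11-oxoundecyl]furan-2-yl}acetate, via alkylborane 13 (not isolated), via diethyl acetal 14 (not isolated)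
Conditions: 6 (1.2 equiv), 9-BBN (0.5 M in THF, 1.25 equiv), 0 °C → rt; then 12 (1.0 equiv), Pd(OAc)2 (4 mol%), PCy3 (8 mol%), K3PO4·H2O (1.3 equiv), THF, rt, 20 h; filter through diatomaceous earth; then TsOH·H2O (0.2 equiv), THF/H2O 5:1, rt, 2 h
Reagents that add atoms: water, O
Why: Anti-Markovnikov hydroboration of the vinyl group, B-alkyl Suzuki–Miyaura coupling with the primary bromide (the bulky electron-rich PCy3 lets coupling outrun β-hydride elimination) and acid-catalysed acetal hydrolysis give the target without touching the stereocentre, whose descriptor changes from S to R only because the CIP priorities change.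

## Compound list

1 | hept-2-yn-1-ol | CCCCC#CCO | starting material
2 | (Z)-hept-2-en-1-ol | CCCC/C=C\CO | intermediate
3 | (Z)-1-chlorohept-2-ene | CCCC/C=C\CCl | intermediate
4 | acrolein diethyl acetal (3,3-diethoxyprop-1-ene) | C=CC(OCC)OCC | starting material
5 | 9-(3,3-diethoxypropyl)-9-borabicyclo[3.3.1]nonane | CCOC(CCB1C2CCCC1CCC2)OCC | intermediate
6 | (4S)-4-ethenyl-1,1-diethoxyoctane, also (3S)-3-(3,3-diethoxypropyl)hept-1-ene | CCCC[C@@H](CCC(OCC)OCC)C=C | intermediate
7 | furan | c1ccoc1 | starting material
8 | 1,5-dibromopentane | BrCCCCCBr | starting material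
9 | 2-furyllithium | [Li]c1ccco1 | intermediate
10 | 2-(5-bromopentyl)furan | BrCCCCCc1ccco1 | intermediate
11 | methyl bromoacetate | COC(=O)CBr | starting material
12 | methyl 2-[5-(5-bromopentyl)furan-2-yl]acetate | COC(=O)Cc1ccc(CCCCCBr)o1 | intermediate
13 | 9-[(3S)-3-butyl-6,6-diethoxyhexyl]-9-borabicyclo[3.3.1]nonane | CCCC[C@@H](CCC(OCC)OCC)CCB1C2CCCC1CCC2 | intermediate
14 | methyl 2-{5-[(8R)-8-butyl-11,11-diethoxyundecyl]furan-2-yl}acetate | CCCC[C@@H](CCC(OCC)OCC)CCCCCCCc1ccc(CC(=O)OC)o1 | intermediate
15 | methyl 2-{5-[(8R)-8-butyl-11-oxoundecyl]furan-2-yl}acetate, also (4R)-4-butyl-11-[5-(2-methoxy-2-oxoethyl)furan-2-yl]undecanal | CCCC[C@@H](CCC=O)CCCCCCCc1ccc(CC(=O)OC)o1 | target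

## Summary

Total step count: 6. Longest linear sequence: 4 (steps 1, 2, 3, 6).

**Steps most likely to fail**

Step 3. The coupling is a known reaction type, but this pair of partners is untested. The acetal-bearing borane may react slowly, and the expected enantiomeric excess is about 85–90%. The product is an oil, so the excess cannot be raised by crystallisation. The fallback keeps the boron homoenolate but uses it for an achiral bond and sets the stereocentre by delivering butyl instead. It sets out from 5. A B-alkyl Suzuki–Miyaura coupling with (E)-3-iodoprop-2-en-1-ol (PdCl2(dppf), aqueous K3PO4, THF/DMF, 50 °C) gives (E)-6,6-diethoxyhex-2-en-1-ol F1. NCS/Me2S converts this into (E)-1-chloro-6,6-diethoxyhex-2-ene F2. Copper-catalysed asymmetric allylic alkylation of F2 with n-BuMgBr (copper thiophene-2-carboxylate 3 mol%, binaphthol-derived phosphoramidite ligand, CH2Cl2, −78 °C) then gives the branched product. This is a well-precedented pairing of an n-alkyl Grignard reagent with an aliphatic (E)-allyl chloride. The fallback comes back to the route at 6.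

Step 6. The sp3–sp3 coupling can lose material to β-hydride elimination, to reduction of the bromide or to enolisation of the furylacetate, and the telescoped hydrolysis must not open the furan. The fallback replaces cross-coupling by metathesis and hydrogenation. It sets out from 6 and from 9 (made as in step 4). Alkylation of 9 with 7-bromohept-1-ene gives 2-(hept-6-en-1-yl)furan F3. Cross-metathesis of 6 with excess F3 (second-generation Hoveyda–Grubbs catalyst, CH2Cl2, 40 °C) gives 2-[(6E,8S)-8-butyl-11,11-diethoxyundec-6-en-1-yl]furan F4; its E/Z ratio does not matter. Hydrogenation with H2 and RhCl(PPh3)3 saturates the disubstituted alkene without touching the furan and gives 2-[(8R)-8-butyl-11,11-diethoxyundecyl]furan F5. The photoredox alkylation of step 5 with 11 then installs the acetate arm. The fallback comes back to the route at 14, which is hydrolysed to 15 as in the last operation of step 6.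

Step 5. The radical C–H alkylation may give low conversion with the furan as limiting reagent, or some attack at a β-position. The fallback replaces the radical step by halogenation and cross-coupling. It sets out from 10. NBS in DMF at −20 °C brominates C5 to give 2-bromo-5-(5-bromopentyl)furan F6, which is used at once. Palladium-catalysed coupling with the Reformatsky reagent BrZnCH2CO2Me, made from 11 and zinc (Pd(dba)2, P(t-Bu)3, THF, rt), reacts only at the sp2 C–Br bond. The fallback comes back to the route at 12.

## Further compounds

F1 | step 3 | (E)-6,6-diethoxyhex-2-en-1-ol | OC/C=C/CCC(OCC)OCC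
F2 | step 3 | (E)-1-chloro-6,6-diethoxyhex-2-ene | ClC/C=C/CCC(OCC)OCC
F3 | step 6 | 2-(hept-6-en-1-yl)furan | C=CCCCCCc1ccco1
F4 | step 6 | 2-[(6E,8S)-8-butyl-11,11-diethoxyundec-6-en-1-yl]furan | CCCC[C@@H](CCC(OCC)OCC)/C=C/CCCCCc1ccco1
F5 | step 6 | 2-[(8R)-8-butyl-11,11-diethoxyundecyl]furan | CCCC[C@@H](CCC(OCC)OCC)CCCCCCCc1ccco1
F6 | step 5 | 2-bromo-5-(5-bromopentyl)furan | BrCCCCCc1ccc(Br)o1
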